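**Slow exits.** In a slow flask you count lifetimes. In the red run at 5.00 min, target, side product and substrate sum to 64.0%, so something unseen holds the rest. I take it to be an intermediate that waits, then leaves with reagent to target or by itself to side product.

the same everywhere: substrate 0.010 M
- red: reagent 1.2 equiv; run made earlier
- teal: reagent 1.7 equiv; run made earlier
- blue: reagent 2.6 equiv; run made earlier
- midnight: reagent 1.20 equiv; a single well-mixed tank run continuously and read at steady state, 50 min in it on average
- dusk: reagent 1.20 equiv (fed, over 25.0 min); a stirred flask in which reagent is dosed at a steady rate over 25.0 min without added volume, worked up at 50 min; time 50 min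
- summer: reagent 1.20 equiv; everything together in a closed stirred flask, run for 50 min; time 50 min
- noon: reagent 1.20 equiv; a single well-mixed tank run continuously and read at steady state, 150 min in it on average

- red (time / min: target / %, side product / %, substrate / %): 5.00: 19.1, 8.5, 36.4; 10.0: 29.0, 11.9, 23.5; 15.0: 33.5, 18.5, 19.9; 20.0: 35.3, 20.5, 18.1; 25.0: 36.5, 24.2, 17.8; 30.0: 38.1, 26.9, 17.7
- teal (time / min: target / %, side product / %, substrate / %): 10.0: 42.4, 12.5, 15.9; 20.0: 52.7, 21.5, 8.9; 30.0: 56.5, 23.8, 8.0; 40.0: 58.6, 24.6, 6.6; 50.0: 59.5, 27.6, 6.3; 60.0: 60.5, 27.3, 4.5
- blue (time / min: target / %, side product / %, substrate / %): 4.00: 41.0, 6.5, 22.3; 12.0: 63.8, 12.0, 7.2; 20.0: 71.3, 14.9, 5.1; 30.0: 76.7, 16.7, 1.3; 50.0: 83.5, 16.3, 0.1; 60.0: 81.3, 16.9, 0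

(standard deviation of a reading: 1 percentage point)

1. the set-up with the highest share of target in all that became target or side product, at the outlet or at the end ("none" if the first two lie within 2 percentage points) (midnight / dusk / summer / noon / none)
2. share of target in all that became target or side product, at the outlet or at the end, midnight
3. share of target in all that became target or side product, at the outlet or at the end, dusk
4. share of target in all that became target or side product, at the outlet or at the end, summer
5. share of target in all that became target or side product, at the outlet or at the end, noon

- the stated concentrations are those of everything mixed, before any reaction; amounts are the same in each set-up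
- what was read earlier has a scatter of 1 percentage point, one standard deviation
- the feed brings no volume worth counting
- the earlier runs were made in a closed, stirred flask

**First estimate.** At fixed [reagent] the target exit is pseudo-first-order, and its lifetime shortens as [reagent] rises. I assume a target costs two reagents and a side product one. The blue run at 4.00 min then keeps 0.0172 M, for a mean of 0.0216 M. Target over side product there reads 6.31, so the exits would tie near 0.00342 M.

**The objection.** One point of scatter is large on 6.5%. So take the teal run's long window. By the same count, reagent falls from 0.00727 M to 0.00217 M, and target gained over side product gained reads 1.22. That gives 0.00386 M. I carry the mean of the two as the tie concentration 0.00364 M, the [reagent] at which both exits have equal lifetimes. The moment share of target is then [reagent]/([reagent]+tie).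

**Summer.** Summer has the red run's charge. At 30.0 min the red count leaves 0.00169 M, a moment share of 31.7%, lower than the 58.6% gathered so far. If that reagent is spent at this split, side product gains 8.76% and target 4.07%, which gives 54.2%. But some reagent may remain, and the split worsens as it falls. These pull opposite ways, so I keep that figure.

**The others.** Summer starts at a moment share of 76.7%. A tank gives one moment share, at its outlet [reagent], and noon's stay is longer on average than midnight's. I rank summer first and noon last.

The forecast gave summer, with 43%, 48%, 52% and 32% for midnight, dusk, summer and noon, and for its two tanks it used “share = rR/(1+rR)”.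

**The result.** The flask gives 51.2%, 52.1%, 56.0% and 39.3% in that order, so summer is best.

    substrate ⇌ intermediate A (K = 0.800, k = 0.00159 s⁻¹)
    substrate + reagent → intermediate B (k = 0.276 M⁻¹ s⁻¹)
    intermediate B → side product (k = 0.00165 s⁻¹)
    reagent + intermediate B → target (k = 0.557 M⁻¹ s⁻¹)
    reagent + intermediate B ⇌ intermediate C (K = 32.0 M⁻¹, k = 0.135 M⁻¹ s⁻¹)

Summer keeps 5.7% of its reagent at 50.0 min, which is 6.83 × 10⁻⁴ M. The tie gives a moment share of 15.8% there, lower than the 56.0% gathered. At 500 min summer's share stands at 51.4%.

**Second flask.** Take summer with 0.0040 M substrate. Its charge of reagent is 1.32 ties, against 3.30 in summer. The moment share starts at 56.9% and ends at 23.3%, so expect less than summer. It gives 44.8%.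

All runs are calculated with made-up constants, noise included.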